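**Plan**

- **Feature:** Ring D, the 3-acyl-2,4,6-trihydroxyphenyl ring on C4 of the flavan, carries oxygen on every second carbon. The flavanyl-bearing carbon and its two C–OH neighbours form a malonyl C3 unit. The ring CH, the third C–OH and the acyl-bearing carbon are C2, C3 and C4 of a 3,5-dioxo ester whose C5 ketone already holds the 8-phenyloctyl chain.
- **Retrosynthesis:** A carboxyl is put back on the ring CH. The two ring-D bonds from the malonyl carbonyl carbons to C2 and C4 of the dioxo ester are then cut together, followed by C4–CH(malonyl), C2–ring B and C4–C5 of the dioxo ester.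
- **Forward order:** Rings A and C come ready-made in 7-hydroxychromone. Ring B is attached at C2 and the malonyl carbon at C4. The chain is joined to allyl acetoacetate, and ring D is closed last from the two halves.
- **Stereochemistry:** C2 (S) is set by the chiral ligand in a rhodium-catalysed 1,4-arylation. C4 is set relative to C2 by attack on the flavan-4-yl cation anti to ring B (2,4-trans). It is 4S in the malonates and 4R in the target through a change of CIP priority only.
- **Ester choice:** The malonate enters ring formation as its bis(pentafluorophenyl) ester and the dioxo ester as its allyl ester. The condensation then needs no alkoxide, and the surplus carboxyl leaves under neutral conditions before the final hydrogenolysis.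

Key step: step 10

Assumption: the (S)-biaryl bisphosphine (S)-MeO-F12-BIPHEP, (6,6'-dimethoxybiphenyl-2,2'-diyl)bis[bis(3,4,5-trifluorophenyl)phosphine], is taken to deliver aryl to the same enone face as (S)-biaryl bisphosphines do with 2-cyclohexenone, which corresponds to 2S in 4. If the rotation of 4 shows the opposite sense, the (R)-ligand is used.

Remark: compounds 1, 3, 6, 11 and 13 are purchasable. The enolisable carbons of 18 and F3 and the double-bond geometry of 7 are configurationally labile and are left undefined.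

**Step 1**
Reactants: 1 7-hydroxychromone
Product: 2 7-(benzyloxy)chromone
Conditions: BnBr (1.2 equiv), K2CO3 (1.5 equiv), acetone, reflux
Reagents that add atoms: benzyl bromide, BrCc1ccccc1
Why: Williamson ether synthesis at the only acidic OH; carbonate in acetone does not open the pyranone ring, and the benzyl ether lasts until the final hydrogenolysis.

**Step 2**
Reactants: 2 7-(benzyloxy)chromone; 3 [4-(benzyloxy)phenyl]boronic acid
Product: 4 (2S)-7-(benzyloxy)-2-[4-(benzyloxy)phenyl]chroman-4-one
Conditions: 3 (2 equiv), [Rh(OH)(cod)]2 (1.5 mol %), (S)-MeO-F12-BIPHEP (3.3 mol %), toluene–H2O 10:1, 25 °C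
Reagents that add atoms: none
Why: Hayashi–Miyaura asymmetric 1,4-addition, established on chromones with electron-poor bisphosphine complexes of monovalent rhodium; the aryl–rhodium species inserts into C2=C3 on the face left open by the ligand and so sets C2 as S, while base-free conditions at room temperature avoid retro-oxa-Michael racemisation.

**Step 3**
Reactants: 4 (2S)-7-(benzyloxy)-2-[4-(benzyloxy)phenyl]chroman-4-one
Product: 5 (2S,4S)-7-(benzyloxy)-2-[4-(benzyloxy)phenyl]chroman-4-ol (2,4-cis)
Conditions: NaBH4 (1.5 equiv), THF–MeOH 4:1, −10 °C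
Reagents that add atoms: none
Why: Borohydride reduction of a flavanone, in which axial hydride delivery to the conformer with equatorial ring B should give the equatorial 2,4-cis alcohol; the C4 configuration is erased in step 5, so its purity is not critical.

**Step 4**
Reactants: 6 dimethyl malonate
Product: 7 methyl 3-methoxy-3-(trimethylsilyloxy)prop-2-enoate
Conditions: Me3SiOTf (1.05 equiv), Et3N (1.1 equiv), Et2O, 0 → 25 °C; salt layer removed, distilled
Reagents that add atoms: trimethylsilyl trifluoromethanesulfonate, C[Si](C)(C)OS(=O)(=O)C(F)(F)F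
Why: Soft enolisation and O-silylation of a malonate with silyl triflate and amine is the standard route to its mono(silyl ketene acetal), which is far more nucleophilic at carbon than the free diester.

**Step 5**
Reactants: 5 (2S,4S)-7-(benzyloxy)-2-[4-(benzyloxy)phenyl]chroman-4-ol; 7 methyl 3-methoxy-3-(trimethylsilyloxy)prop-2-enoate
Product: 8 dimethyl 2-{(2S,4S)-7-(benzyloxy)-2-[4-(benzyloxy)phenyl]chroman-4-yl}malonate (2,4-trans)
Conditions: 7 (2.5 equiv), Me3SiOTf (0.2 equiv), CH2Cl2, −78 → −40 °C; Et3N quench
Reagents that add atoms: none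
Why: Mukaiyama-type SN1 alkylation, as in known C4 substitutions of flavan-4-ols by silyl enol ethers, allylsilanes and arenes; the C4 cation is stabilised by O1 (ortho) and the 7-benzyloxy group (para), and pseudo-axial attack on the face anti to the equatorial ring B sets C4 in the 2,4-trans sense.

**Step 6**
Reactants: 8 dimethyl 2-{(2S,4S)-7-(benzyloxy)-2-[4-(benzyloxy)phenyl]chroman-4-yl}malonate
Product: 9 2-{(2S,4S)-7-(benzyloxy)-2-[4-(benzyloxy)phenyl]chroman-4-yl}malonic acid
Conditions: LiOH·H2O (8 equiv), THF–MeOH–H2O 3:1:1, 45 °C; 1 M HCl to pH 2, 0 °C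
Reagents that add atoms: lithium hydroxide, [Li+].[OH-]
Why: Saponification of a 2-alkylmalonate; the benzyl ethers and both stereocentres (no acidic C–H, no β-leaving group) are inert to hydroxide, and cold acidification avoids decarboxylation.

**Step 7**
Reactants: 9 2-{(2S,4S)-7-(benzyloxy)-2-[4-(benzyloxy)phenyl]chroman-4-yl}malonic acid
Product: 10 bis(pentafluorophenyl) 2-{(2S,4S)-7-(benzyloxy)-2-[4-(benzyloxy)phenyl]chroman-4-yl}malonate
Conditions: C6F5OH (2.3 equiv), DCC (2.2 equiv), EtOAc, 0 → 25 °C; filtered, short silica plug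
Reagents that add atoms: pentafluorophenol, Oc1c(F)c(F)c(F)c(F)c1F
Why: Carbodiimide formation of pentafluorophenyl active esters is routine and runs without added acid or base at or below room temperature, so neither decarboxylation nor opening of ring C should intervene, and both carboxyls become good nucleofuges.

**Step 8**
Reactants: 11 9-phenylnonanoic acid
Product: 12 N-methoxy-N-methyl-9-phenylnonanamide
Conditions: MeNH(OMe)·HCl (1.2 equiv), EDC·HCl (1.2 equiv), Et3N (2.4 equiv), CH2Cl2, 0 → 25 °C
Reagents that add atoms: N,O-dimethylhydroxylamine hydrochloride, CNOC.Cl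
Why: Standard carbodiimide amidation of an unhindered acid to its Weinreb amide.

**Step 9**
Reactants: 12 N-methoxy-N-methyl-9-phenylnonanamide; 13 allyl acetoacetate
Product: 15 allyl 3,5-dioxo-13-phenyltridecanoate, via dilithium dienolate 14 (not isolated)
Conditions: 13 (2 equiv), LiN(iPr)2 (4.1 equiv), THF, −78 → 0 °C; 12, −78 → 0 °C; 1 M HCl, 0 °C
Reagents that add atoms: none
Why: γ-Acylation of an acetoacetate dianion by a Weinreb amide, a known route to 3,5-dioxo esters; the chelated tetrahedral adduct persists until the quench and prevents over-addition and proton exchange with the more acidic product.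

**Step 10**
Reactants: 10 bis(pentafluorophenyl) 2-{(2S,4S)-7-(benzyloxy)-2-[4-(benzyloxy)phenyl]chroman-4-yl}malonate; 15 allyl 3,5-dioxo-13-phenyltridecanoate
Product: 19 allyl 3-{(2S,4R)-7-(benzyloxy)-2-[4-(benzyloxy)phenyl]chroman-4-yl}-2,4,6-trihydroxy-5-(9-phenylnonanoyl)benzoate, via disodium dienolate 16 (not isolated), via aryloxycarbonyl ketene 17 (not isolated), via open-chain Claisen adduct 18 (not isolated)
Conditions: 15 (1.3 equiv), NaH (5 equiv), THF, 0 → 25 °C; 10 in THF added over 2 h, −20 → 40 °C; 1 M HCl, 0 °C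
Reagents that add atoms: none
Why: Proposed new method: sodium hydride turns 15 into the C2,C4-dienolate 16 and removes the malonyl α-proton of 10, whose enolate expels pentafluorophenoxide (E1cB) to the sterically open ketene 17; C2 of 16 adds to the ketene carbon (crossed Claisen acylation, adduct 18), C4 then displaces the second pentafluorophenoxide in a Dieckmann closure, and threefold enolisation to the phloroglucinol anion makes the sequence irreversible. The closest known reactions are the double Claisen condensation of 3-oxoglutarates with malonates to phloroglucinol dicarboxylates, the cyclocondensation of 2-substituted bis(aryl) active malonates with 1,3-dinucleophiles through aryloxycarbonyl ketenes, and the Claisen-mode cyclisation of 3,5,7-trioxo esters to acylphloroglucinols; new here is the pairing of a 2-sec-alkylmalonate with a 3,5-dioxoalkanoate. Ring D closes as a six-membered carbocycle in the 6-exo-trig mode (6-(enolendo)-exo-trig with respect to the C3–C4 enolate). No stereocentre is created, and C2 and C4 of the flavan bear neither an acidic hydrogen nor a leaving group under base, so both keep their configuration. The step needs C- over O-acylation (2-pyranone closure), reaction at C2 and C4 rather than C6, and survival of the acyl chain: only C2 and C4 are doubly activated and hydride does not metalate C6, full dienolate formation masks the allyl ester and the ketones against lactonisation, the absence of alkoxide removes the retro-Claisen pathway, and the carbanionic C4 should outrun the enolate oxygens. Because the two acyl termini of 10 are identical, either order of attack gives the same constitution, with the flavanyl carbon between two hydroxyls.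

**Step 11**
Reactants: 19 allyl 3-{(2S,4R)-7-(benzyloxy)-2-[4-(benzyloxy)phenyl]chroman-4-yl}-2,4,6-trihydroxy-5-(9-phenylnonanoyl)benzoate
Product: 21 1-(3-{(2S,4R)-7-(benzyloxy)-2-[4-(benzyloxy)phenyl]chroman-4-yl}-2,4,6-trihydroxyphenyl)-9-phenylnonan-1-one, via free trihydroxybenzoic acid 20 (not isolated)
Conditions: Pd(PPh3)4 (5 mol %), N-methylaniline (3 equiv), 1,4-dioxane, 25 °C; then H2O (5 vol %), 80 °C
Reagents that add atoms: none
Why: Tsuji–Trost deallylation, in which zerovalent palladium ionises the allyl ester and N-methylaniline takes up the allyl group, followed by the protodecarboxylation typical of phloroglucinol carboxylic acids (ipso-protonation of a β-keto-acid tautomer), run while the benzyl ethers still block quinone-methide epimerisation at C2.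

**Step 12**
Reactants: 21 1-(3-{(2S,4R)-7-(benzyloxy)-2-[4-(benzyloxy)phenyl]chroman-4-yl}-2,4,6-trihydroxyphenyl)-9-phenylnonan-1-one
Product: 22 (+)-myristinin D
Conditions: H2 (1 atm), 10% Pd/C, EtOAc–MeOH 1:1, 25 °C
Reagents that add atoms: none
Why: Hydrogenolysis of aryl benzyl ethers, the usual last step for polyphenolic flavans; the hydrogen-bonded aryl ketone, the cyclic O1–C2 ether and the C4–aryl bond react much more slowly at 1 atm, and no stereocentre is touched.

**Compound list**

1 | 7-hydroxychromone | O=c1ccoc2cc(O)ccc12 | starting material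
2 | 7-(benzyloxy)chromone | O=c1ccoc2cc(OCc3ccccc3)ccc12 | intermediate
3 | [4-(benzyloxy)phenyl]boronic acid | OB(O)c1ccc(OCc2ccccc2)cc1 | starting material
4 | (2S)-7-(benzyloxy)-2-[4-(benzyloxy)phenyl]chroman-4-one | O=C1C[C@@H](c2ccc(OCc3ccccc3)cc2)Oc2cc(OCc3ccccc3)ccc21 | intermediate
5 | (2S,4S)-7-(benzyloxy)-2-[4-(benzyloxy)phenyl]chroman-4-ol, 2,4-cis | O[C@H]1C[C@@H](c2ccc(OCc3ccccc3)cc2)Oc2cc(OCc3ccccc3)ccc21 | intermediate
6 | dimethyl malonate | COC(=O)CC(=O)OC | starting material
7 | methyl 3-methoxy-3-(trimethylsilyloxy)prop-2-enoate | COC(=O)C=C(OC)O[Si](C)(C)C | intermediate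
8 | dimethyl 2-{(2S,4S)-7-(benzyloxy)-2-[4-(benzyloxy)phenyl]chroman-4-yl}malonate, 2,4-trans | COC(=O)C(C(=O)OC)[C@@H]1C[C@@H](c2ccc(OCc3ccccc3)cc2)Oc2cc(OCc3ccccc3)ccc21 | intermediate
9 | 2-{(2S,4S)-7-(benzyloxy)-2-[4-(benzyloxy)phenyl]chroman-4-yl}malonic acid | OC(=O)C(C(=O)O)[C@@H]1C[C@@H](c2ccc(OCc3ccccc3)cc2)Oc2cc(OCc3ccccc3)ccc21 | intermediate
10 | bis(pentafluorophenyl) 2-{(2S,4S)-7-(benzyloxy)-2-[4-(benzyloxy)phenyl]chroman-4-yl}malonate | O=C(Oc1c(F)c(F)c(F)c(F)c1F)C(C(=O)Oc1c(F)c(F)c(F)c(F)c1F)[C@@H]1C[C@@H](c2ccc(OCc3ccccc3)cc2)Oc2cc(OCc3ccccc3)ccc21 | intermediate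
11 | 9-phenylnonanoic acid | OC(=O)CCCCCCCCc1ccccc1 | starting material
12 | N-methoxy-N-methyl-9-phenylnonanamide | CON(C)C(=O)CCCCCCCCc1ccccc1 | intermediate
13 | allyl acetoacetate | CC(=O)CC(=O)OCC=C | starting material
14 | dilithium dienolate of allyl acetoacetate | [Li+].[Li+].C=C([O-])C=C([O-])OCC=C | intermediate
15 | allyl 3,5-dioxo-13-phenyltridecanoate | C=CCOC(=O)CC(=O)CC(=O)CCCCCCCCc1ccccc1 | intermediate
16 | disodium C2,C4-dienolate of 15 | [Na+].[Na+].C=CCOC([O-])=CC(=O)C=C([O-])CCCCCCCCc1ccccc1 | intermediate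
17 | pentafluorophenyl 2-{(2S,4R)-7-(benzyloxy)-2-[4-(benzyloxy)phenyl]chroman-4-yl}-3-oxoprop-2-enoate (ketene) | O=C=C(C(=O)Oc1c(F)c(F)c(F)c(F)c1F)[C@@H]1C[C@@H](c2ccc(OCc3ccccc3)cc2)Oc2cc(OCc3ccccc3)ccc21 | intermediate
18 | allyl 2-[2-{(2S,4S)-7-(benzyloxy)-2-[4-(benzyloxy)phenyl]chroman-4-yl}-3-oxo-3-(pentafluorophenoxy)propanoyl]-3,5-dioxo-13-phenyltridecanoate (enolisable centres undefined) | C=CCOC(=O)C(C(=O)CC(=O)CCCCCCCCc1ccccc1)C(=O)C(C(=O)Oc1c(F)c(F)c(F)c(F)c1F)[C@@H]1C[C@@H](c2ccc(OCc3ccccc3)cc2)Oc2cc(OCc3ccccc3)ccc21 | intermediate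
19 | allyl 3-{(2S,4R)-7-(benzyloxy)-2-[4-(benzyloxy)phenyl]chroman-4-yl}-2,4,6-trihydroxy-5-(9-phenylnonanoyl)benzoate | C=CCOC(=O)c1c(O)c(C(=O)CCCCCCCCc2ccccc2)c(O)c([C@@H]2C[C@@H](c3ccc(OCc4ccccc4)cc3)Oc3cc(OCc4ccccc4)ccc32)c1O | intermediate
20 | 3-{(2S,4R)-7-(benzyloxy)-2-[4-(benzyloxy)phenyl]chroman-4-yl}-2,4,6-trihydroxy-5-(9-phenylnonanoyl)benzoic acid | OC(=O)c1c(O)c(C(=O)CCCCCCCCc2ccccc2)c(O)c([C@@H]2C[C@@H](c3ccc(OCc4ccccc4)cc3)Oc3cc(OCc4ccccc4)ccc32)c1O | intermediate
21 | 1-(3-{(2S,4R)-7-(benzyloxy)-2-[4-(benzyloxy)phenyl]chroman-4-yl}-2,4,6-trihydroxyphenyl)-9-phenylnonan-1-one | O=C(CCCCCCCCc1ccccc1)c1c(O)cc(O)c([C@@H]2C[C@@H](c3ccc(OCc4ccccc4)cc3)Oc3cc(OCc4ccccc4)ccc32)c1O | intermediate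
22 | (+)-myristinin D, 1-{2,4,6-trihydroxy-3-[(2S,4R)-7-hydroxy-2-(4-hydroxyphenyl)chroman-4-yl]phenyl}-9-phenylnonan-1-one | O=C(CCCCCCCCc1ccccc1)c1c(O)cc(O)c([C@@H]2C[C@@H](c3ccc(O)cc3)Oc3cc(O)ccc32)c1O | target

**Step count**

- Total: 12 steps.
- Longest linear sequence: 9 steps (1, 2, 3, 5, 6, 7, 10, 11, 12).

**Steps most likely to fail**

1. **Step 10 (carries the label).**
   - What may go wrong: O-acylation and enol-lactone closure may outrun the second C–C bond formation. The ketene may oligomerise. Proton transfer may stall the sequence after the first acylation.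
   - Fallback (known chemistry, ring D brought in intact): the sequence sets out from 11 and 5. Phloroglucinol is C-acylated with 11 in BF3·OEt2 at 80 °C (Friedel–Crafts acylation) to 1-(2,4,6-trihydroxyphenyl)-9-phenylnonan-1-one F1. F1 is then alkylated at one of its two equivalent free ring carbons by the cation of 5 (cat. p-TsOH, dioxane, 25 °C). This is the Friedel–Crafts benzylation of an acylphloroglucinol by a flavan-4-ol. The same attack anti to ring B favours the trans product, and the cis isomer is removed by chromatography. The sequence comes back to the route at 21.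

2. **Step 5.**
   - What may go wrong: the C4 cation may lose a proton to the flav-3-ene, which then oligomerises. Facial selectivity may be modest. Ring C may open reversibly at O1–C2 under the Lewis acid, eroding the C2 configuration.
   - Fallback: the sequence sets out from 5. The hydroxyl is displaced with inversion and without a free cation by Meldrum's acid under Mitsunobu conditions (PPh3, DIAD, toluene, 0 °C). This turns the 2,4-cis alcohol into the 2,4-trans compound 5-{(2S,4S)-7-(benzyloxy)-2-[4-(benzyloxy)phenyl]chroman-4-yl}-2,2-dimethyl-1,3-dioxane-4,6-dione F2. Heating F2 with pentafluorophenol (toluene, 90 °C) gives 2-{(2S,4S)-7-(benzyloxy)-2-[4-(benzyloxy)phenyl]chroman-4-yl}-3-oxo-3-(pentafluorophenoxy)propanoic acid F3. DCC with C6F5OH esterifies the remaining carboxyl. The sequence comes back to the route at 10 and makes steps 4 and 6 unnecessary.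

3. **Step 11.**
   - What may go wrong: the electron-rich ring D may capture the π-allyl palladium species (C- or O-allylation) in competition with the amine. Loss of CO2 may be sluggish because the acyl group lowers the basicity of the ipso carbon, so that long heating is needed.
   - Fallback: the surplus carboxyl is carried as a benzyl ester and unmasked together with the phenols. The sequence sets out from 12, which acylates the dianion of benzyl acetoacetate (conditions of step 9) to benzyl 3,5-dioxo-13-phenyltridecanoate F4. Condensation of F4 with 10 under the conditions of step 10 gives benzyl 3-{(2S,4R)-7-(benzyloxy)-2-[4-(benzyloxy)phenyl]chroman-4-yl}-2,4,6-trihydroxy-5-(9-phenylnonanoyl)benzoate F5. Hydrogenolysis (H2, Pd/C, EtOAc–MeOH) removes all three benzyl groups to 2,4,6-trihydroxy-3-[(2S,4R)-7-hydroxy-2-(4-hydroxyphenyl)chroman-4-yl]-5-(9-phenylnonanoyl)benzoic acid F6. F6 should lose CO2 on gentle warming in faintly acidic solution (trace AcOH, 45 °C), where phenoxide-driven epimerisation at C2 is suppressed. The sequence comes back to the route at 22.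

**Further compounds**

F1 | step 10 | 1-(2,4,6-trihydroxyphenyl)-9-phenylnonan-1-one | O=C(CCCCCCCCc1ccccc1)c1c(O)cc(O)cc1O
F2 | step 5 | 5-{(2S,4S)-7-(benzyloxy)-2-[4-(benzyloxy)phenyl]chroman-4-yl}-2,2-dimethyl-1,3-dioxane-4,6-dione | CC1(C)OC(=O)C(C(=O)O1)[C@@H]1C[C@@H](c2ccc(OCc3ccccc3)cc2)Oc2cc(OCc3ccccc3)ccc21
F3 | step 5 | 2-{(2S,4S)-7-(benzyloxy)-2-[4-(benzyloxy)phenyl]chroman-4-yl}-3-oxo-3-(pentafluorophenoxy)propanoic acid | OC(=O)C(C(=O)Oc1c(F)c(F)c(F)c(F)c1F)[C@@H]1C[C@@H](c2ccc(OCc3ccccc3)cc2)Oc2cc(OCc3ccccc3)ccc21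
F4 | step 11 | benzyl 3,5-dioxo-13-phenyltridecanoate | O=C(CC(=O)CC(=O)CCCCCCCCc1ccccc1)OCc1ccccc1
F5 | step 11 | benzyl 3-{(2S,4R)-7-(benzyloxy)-2-[4-(benzyloxy)phenyl]chroman-4-yl}-2,4,6-trihydroxy-5-(9-phenylnonanoyl)benzoate | O=C(OCc1ccccc1)c1c(O)c(C(=O)CCCCCCCCc2ccccc2)c(O)c([C@@H]2C[C@@H](c3ccc(OCc4ccccc4)cc3)Oc3cc(OCc4ccccc4)ccc32)c1O
F6 | step 11 | 2,4,6-trihydroxy-3-[(2S,4R)-7-hydroxy-2-(4-hydroxyphenyl)chroman-4-yl]-5-(9-phenylnonanoyl)benzoic acid | OC(=O)c1c(O)c(C(=O)CCCCCCCCc2ccccc2)c(O)c([C@@H]2C[C@@H](c3ccc(O)cc3)Oc3cc(O)ccc32)c1O
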